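The numbers of this flask are assumed; the run is a simulation.

One mole of substrate is the unit of these books, kept for the closed flask eta.

| flask | substrate | partner | second reagent | third reagent | remark | time |
|---|---|---|---|---|---|---|
| theta | 0.12 M | 0.132 M | 0.240 M | 0.0960 M | one stirred flow tank at steady state, fed with the mixture as stated, mean residence time 50 min |  |
| eta | 0.12 M | 0.132 M | 0.240 M | 0.0960 M | everything together in a closed stirred flask, run for 50 min | 50 min |
| delta | 0.12 M | 0.132 M | 0.240 M | 0.0960 M (fed, over 25.0 min) | a stirred flask in which third reagent is dosed at a steady rate over 25.0 min without added volume, worked up at 50 min | 50 min |
| alpha | 0.12 M | 0.132 M | 0.240 M | 0.0960 M | a single well-mixed tank run continuously and read at steady state, 250 min in it on average |  |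

    substrate + partner → intermediate A (k1 = 0.0256 L mol⁻¹ s⁻¹)
    second reagent + intermediate A → intermediate B (k2 = 6.12 × 10⁻⁴ L mol⁻¹ s⁻¹)
    second reagent ⇌ dormant form (K3 = 1.46, k3 = 7.00 × 10⁻⁴ s⁻¹)
    substrate + second reagent → side product (k4 = 0.0281 L mol⁻¹ s⁻¹)
    third reagent + intermediate B → target (k5 = 0.00159 L mol⁻¹ s⁻¹)

- the set-up with the highest amount of intermediate A at the outlet or at the end, in percent of the substrate put in ("none" if the first two lie within 2 percentage points) (theta / eta / delta / alpha / none)
- amount of intermediate A at the outlet or at the end, in percent of the substrate put in, theta
- amount of intermediate A at the outlet or at the end, in percent of the substrate put in, eta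
- amount of intermediate A at the outlet or at the end, in percent of the substrate put in, delta
- amount of intermediate A at the outlet or at the end, in percent of the substrate put in, alpha

- the stated concentrations are those of everything mixed, before any reaction; amounts are the same in each set-up
- the feed brings no volume worth counting
- run time (eta): 50 min

**Ledger for eta, my own reckoning**

1. Substrate is the limiting reagent: its 0.12 M stands below the 0.132 M of partner. Partner and second reagent compete for it.

2. Substrate's half-life against both, at charged concentrations, is 1.14 min, shorter than the 17 min of second reagent's forward step into the dormant form. The competition in eta is therefore reckoned at the charge.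

3. Let f be the share of substrate taken by partner, the partner's rate on substrate divided by the sum of both rates: 33.4%. The remainder, 66.6%, is entered as side product.

4. Check of the freeze: these entries take partner to 0.0919 M and second reagent, free and dormant forms counted together, to 0.160 M. Their ratio moves from 0.550 to 0.574, so f may stand as one number.

5. Second reagent then relaxes towards the dormant form with a half-time of 9.79 min, shorter than the run. Its free level is frozen at 0.0651 M.

6. Held at that level for the whole run, although free second reagent stands higher in the first minutes, intermediate A survives the step to intermediate B with an estimated fraction 0.887. The books close in eta at 29.6% intermediate A, 3.76% passed on to intermediate B and beyond, and 66.6% side product.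

7. Third reagent appears only in the equation of intermediate B, so delta carries the same ledger. The two tanks are not entered here.

**The forecast**

The forecast names theta as best, with 35.9% for theta, 31% for eta, 31% for delta and 29.7% for alpha. Its ground is this: “the 50-minute tank does best because its low, partly dormant second reagent favours intermediate A”. For eta, my 29.6% lies below its 31%.

**The simulation**

Best is theta: theta gives 35.8%, eta 30.6%, delta 30.6% and alpha 29.7%.

In eta, substrate's half-life against both partner and second reagent, at charged concentrations, of 1.14 min stands against 17 min for the forward step into the dormant form alone. The share f of 33.4% lies 2.8 percentage points above the 30.6% of intermediate A read at the end. In delta, left to 500 min, f and the same free level of second reagent give 10.1% intermediate A, and the simulation gives 11.8%.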